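The data come from a simulation with made-up constants, and the scatter is random.

X gained and J lost count nearly one amount: at 15.0 min the theta run adds up to 100% of its charge and the delta run to 99.2%, within the scatter of the readings. The delta run may therefore take the mean of its two counts, 1.60% converted, though this mean carries a scatter of 44.2% of its own value. The next charge is to be picked from four flasks, and the aim is the most X at the end.

| flask | J | D | remark | time |
|---|---|---|---|---|
| theta | 0.19 M | 3.2 mM | run made earlier |  |
| delta | 1.5 M | 3.2 mM | run made earlier |  |
| spring | 0.15 M | 3.2 mM |  | 15 min |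
| dawn | 0.30 M | 3.2 mM |  | 15 min |
| autumn | 0.60 M | 3.2 mM |  | 15 min |
| winter | 1.2 M | 3.2 mM |  | 15 min |

- theta (time / min: X / %, J / %): 1.33: 2.5, 97.8; 2.00: 3.2, 93.3; 3.00: 8.1, 94.5; 5.00: 12.3, 89.8; 10.0: 21.1, 76.6; 15.0: 33.5, 66.6
- delta (time / min: X / %, J / %): 2.50: 0, 100.0; 5.00: 0, 99.5; 8.00: 0.7, 99.8; 10.0: 0.9, 98.7; 12.0: 2.3, 98.4; 15.0: 1.2, 98.0

(standard deviation of a reading: 1 percentage point)

- percentages count the J that a species holds: one G counts as two
- the numbers in the tables scatter by 1 percentage point (one standard deviation)
- steps that have been proposed: L -> D + X; Q <-> L; J + Q <-> G; J + D <-> Q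
- "hardly changes" means that all values lie within two and a half points (for a concentration: within two and a half percent of the largest)

* [X] at the end for spring, dawn, autumn, winter, in this order
* how that number moves from the first to the last of them (rises all the way / falls, then rises / falls all the way / hardly changes / rises, then falls)

My own reckoning works in logarithms, where the row of cX against cJ is drawn as two straight arms. On the low arm a fixed fraction converts, taken from theta's 33.5%, so the slope is plus one. On the high arm, delta yields 0.0240 M, less than theta's 0.0636 M, although its charge is larger. This suggests that J holds catalyst back as G. If G is the main form of the catalyst, the slope is minus one and the product A = cX·cJ stays constant, here read from delta as 0.0360 M^2.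

The square root of A over theta's fraction gives 0.328 M: this is the crossing concentration, the charge at which the two arms meet. A root halves a logarithm, so delta's scatter leaves a range from 0.245 M to 0.394 M. That range holds dawn's 0.30 M but not spring's 0.15 M, autumn's 0.60 M or winter's 1.2 M, so the charge to make is dawn's.

The forecast gives 0.06 M, 0.062 M, 0.046 M and 0.029 M, a row that rises, then falls, and says: “The first two are nearly tied”.

The flasks give 0.0549 M, 0.0652 M, 0.0501 M and 0.0298 M, a row that rises, then falls, and dawn stands highest.

    L → D + X (k = 0.233 s⁻¹)
    Q ⇌ L (K = 3.00, k = 0.227 s⁻¹)
    J + Q ⇌ G, settled at all times (K = 12.0 M⁻¹)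
    J + D ⇌ Q (K = 23.0 M⁻¹, k = 0.269 M⁻¹ s⁻¹)

In the spring flask, L has a half-life of 3.0 s on its path to D + X at 7.01 min, far shorter than the 19 min of J by the forward path from J + D to Q alone at 15.0 min. At 7.01 min in the spring flask, L is made and used up at a ratio of 0.999, each step taken net. The row turns at 0.28 M, below the crossing concentration of 0.328 M. For the winter flask, A over 1.2 M gives 0.0300 M against the 0.0298 M that stands there, and the local order of that flask is −0.84.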